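**Plan**

1. Locants: ring C1 (angelate), C2, C3 (CH3), C4 (OAc), C5, C6; chain C7 (CH3), C8, C9 (OAc), C10=C11.
2. Retrosynthesis: the three ester C–O bonds are cut first; C1–O and C4–O are traced back to a C1 nitro group and a C4 ketone; the ring bonds C1–C2 and C5–C6 are then cut together; last, the chain bond C8–C9 is cut.
3. Enabling feature: the cyclohexane C1–C6 carries oxygen at C1 and C4 (1,4-related) and the chain at C6 trans to the C1 oxygen. This is the pattern of a [4+2] union of an (E)-alkene C1=C6, bearing an electron-withdrawing nitrogen group at C1, with a 2-oxygenated 3-methylbutadiene C2=C3–C4=C5.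
4. Forward: the C7–C11 chain is built (C8–C9 by acylation of a zinc reagent), C1 is added by a Henry reaction, and the single ring is closed around the chain in one catalytic formal [4+2] step; only functional-group changes follow.
5. The 2-oxy diene is used as the free dienol of an allyl β-keto ester (ester at C5), not as its silyl ether. A thermal Diels–Alder reaction would leave the C6 face to the weak bias of C7 (H, CH3, CH2R), whereas the acidic donor lets a chiral hydrogen-bond donor bound to the nitro group choose it.
6. Stereochemistry: C7 from methyl (R)-3-hydroxy-2-methylpropanoate; C9 by oxazaborolidine reduction; C6 by the thiourea catalyst; C3 by equilibration (equatorial); C4 by equatorial hydride attack (axial OH); C1 by catalyst-directed axial hydride delivery (equatorial OH); the (Z)-ester from angelic acid.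

Key step: step 10

Remark: the (R,R)-form of the thiourea catalyst is taken to give (R)-adducts from aryl nitroalkenes and 1,3-dicarbonyl donors; on that premise the (S,S)-form attacks the C6 face required here.

**Route**

Step 1
Reactants: 1 methyl (R)-3-hydroxy-2-methylpropanoate
Product: 2 methyl (S)-3-iodo-2-methylpropanoate
Conditions: I2, PPh3, imidazole, CH2Cl2, 0 °C → rt
Reagents that add atoms: iodine, II
Why: Appel-type iodination replaces the primary hydroxyl by SN2 attack of iodide at the CH2 group, so the neighbouring stereocentre is untouched (the descriptor changes only because the iodomethyl arm gains priority).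

Step 2
Reactants: 2 methyl (S)-3-iodo-2-methylpropanoate; 3 3-methylbut-2-enoyl chloride
Product: 5 methyl (R)-2,6-dimethyl-4-oxohept-5-enoate, via organozinc iodide 4 (not isolated)
Conditions: Zn dust (activated with BrCH2CH2Br and Me3SiCl), THF, 40 °C; then 3, Pd(PPh3)4 (5 mol %), 0 °C → rt
Reagents that add atoms: none
Why: Zinc inserts into the primary C–I bond to give an ester-chelated homoenolate that does not eliminate, and zerovalent palladium catalyses its Negishi acylation by the acid chloride faster than any conjugate addition to the enone formed, so C8–C9 is made without touching C7.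

Step 3
Reactants: 5 methyl (R)-2,6-dimethyl-4-oxohept-5-enoate
Product: 6 methyl (2R,4R)-4-hydroxy-2,6-dimethylhept-5-enoate
Conditions: (S)-Me-CBS oxazaborolidine [(S)-1-methyl-3,3-diphenyl-tetrahydro-1H,3H-pyrrolo[1,2-c][1,3,2]oxazaborole] (0.2 equiv), BH3·SMe2 (0.7 equiv), THF, −30 °C; MeOH quench; crude used at once
Reagents that add atoms: none
Why: Corey–Bakshi–Shibata reduction, in which the (S)-oxazaborolidine binds the ketone anti to the alkenyl group (the large substituent) and delivers hydride to the face giving the (R)-carbinol at C9 regardless of the remote C7 centre; the cold neutral work-up and immediate silylation are meant to forestall γ-lactonisation of the 4-hydroxy ester.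

Step 4
Reactants: 6 methyl (2R,4R)-4-hydroxy-2,6-dimethylhept-5-enoate
Product: 7 methyl (2R,4R)-4-[(tert-butyldimethylsilyl)oxy]-2,6-dimethylhept-5-enoate
Conditions: t-BuMe2SiOTf, 2,6-lutidine, CH2Cl2, −78 → 0 °C
Reagents that add atoms: tert-butyldimethylsilyl trifluoromethanesulfonate, CC(C)(C)[Si](C)(C)OS(=O)(=O)C(F)(F)F
Why: O-silylation of the secondary allylic alcohol with a silyl triflate and a hindered pyridine base is fast at low temperature and blocks both lactone formation and a later oxa-Michael addition to the nitroalkene.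

Step 5
Reactants: 7 methyl (2R,4R)-4-[(tert-butyldimethylsilyl)oxy]-2,6-dimethylhept-5-enoate
Product: 8 (2R,4R)-4-[(tert-butyldimethylsilyl)oxy]-2,6-dimethylhept-5-enal
Conditions: i-Bu2AlH (1.1 equiv), CH2Cl2, −78 °C; MeOH, then aq potassium sodium tartrate
Reagents that add atoms: none
Why: Partial hydride reduction of the methyl ester stops at the aluminium hemiacetal at −78 °C and releases the aldehyde on work-up, and since no base is present the α-stereocentre C7 should be retained.

Step 6
Reactants: 8 (2R,4R)-4-[(tert-butyldimethylsilyl)oxy]-2,6-dimethylhept-5-enal; 9 nitromethane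
Product: 10 (3R,5R)-5-[(tert-butyldimethylsilyl)oxy]-3,7-dimethyl-1-nitrooct-6-en-2-ol (both C2 epimers)
Conditions: MeNO2 (10 equiv), Et3N (0.3 equiv), THF, 0 °C → rt
Reagents that add atoms: none
Why: Henry (nitroaldol) reaction, in which the nitronate of nitromethane adds to the aldehyde under catalytic amine base and forms C1–C6; the new carbinol centre is of no consequence because the next step removes it.

Step 7
Reactants: 10 (3R,5R)-5-[(tert-butyldimethylsilyl)oxy]-3,7-dimethyl-1-nitrooct-6-en-2-ol
Product: 12 (1E,3R,5R)-5-[(tert-butyldimethylsilyl)oxy]-3,7-dimethyl-1-nitroocta-1,6-diene, via nitro mesylate 11 (not isolated)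
Conditions: MsCl, Et3N, CH2Cl2, −40 → 0 °C
Reagents that add atoms: none
Why: Mesylation followed by E1cB elimination of the β-nitro alcohol gives the conjugated nitroalkene as its thermodynamically preferred (E)-isomer, and the low temperature with a limited amount of base is meant to avoid γ-deprotonation that would endanger C7.

Step 8
Reactants: 13 allyl acetate; 14 methacrolein (2-methylprop-2-enal)
Product: 16 allyl 3-hydroxy-4-methylpent-4-enoate (racemic), via lithium enolate 15 (not isolated)
Conditions: LiN(i-Pr)2, THF, −78 °C; then 14, −78 °C; aq NH4Cl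
Reagents that add atoms: none
Why: Aldol addition of the lithium ester enolate to the aldehyde carbon of methacrolein (1,2-addition at −78 °C) gives the β-hydroxy ester, whose racemic carbinol centre is oxidised away in the next step.

Step 9
Reactants: 16 allyl 3-hydroxy-4-methylpent-4-enoate
Product: 17 allyl 4-methyl-3-oxopent-4-enoate
Conditions: DMP [1,1,1-tris(acetyloxy)-1,2-benziodoxol-3(1H)-one], NaHCO3, CH2Cl2, 0 °C → rt; used at once
Reagents that add atoms: none
Why: Dess–Martin oxidation converts the allylic β-hydroxy ester into the γ,δ-unsaturated β-keto ester under buffered neutral conditions that spare the polymerisable isopropenyl ketone.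

Step 10
Reactants: 12 (1E,3R,5R)-5-[(tert-butyldimethylsilyl)oxy]-3,7-dimethyl-1-nitroocta-1,6-diene; 17 allyl 4-methyl-3-oxopent-4-enoate
Product: 19 allyl 3-methyl-5-nitro-2-oxo-6-[(2R,4R)-4-[(tert-butyldimethylsilyl)oxy]-6-methylhept-5-en-2-yl]cyclohexane-1-carboxylate (plan locants: ester on C5; ketone C4; methyl C3; nitro C1; chain C6; C1/C3/C6 substituents equatorial; C5 as epimers and enol), via acyclic Michael adduct 18 (not isolated)
Conditions: 1-[3,5-bis(trifluoromethyl)phenyl]-3-[(1S,2S)-2-(dimethylamino)cyclohexyl]thiourea (10 mol %), 17 (1.5 equiv, added slowly), toluene, rt; then 1,1,3,3-tetramethylguanidine (0.2 equiv), MeCN, 0 °C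
Reagents that add atoms: none
Why: This is a formal [4+2] cycloaddition run as a tandem Michael reaction: the thiourea holds the nitro group of 12 by two N–H···O bonds while its dimethylamino group deprotonates 17, which reacts as its dienol (a 2-hydroxy-3-methylbuta-1,3-diene with an ester at C5) so that C5 adds to C6, and tetramethylguanidine then converts the C1 nitro group into a nitronate that adds to the enone terminus C2. The closest known reaction type is the bifunctional-thiourea-catalysed tandem Michael reaction of γ,δ-unsaturated β-keto esters with nitroalkenes, the stepwise ionic counterpart of the nitroalkene Diels–Alder reaction. The six-membered ring is closed by the C1–C2 bond in a 6-endo-trig conjugate addition of the nitronate. C6 is set by the catalyst, the (S,S)-enantiomer being chosen so that C5 attacks the face that gives the C6 configuration of the target, while C1, C3 and C5 are all epimerisable and should settle with nitro, methyl and ester equatorial (C1 nitro trans to the C6 chain). The step needs π-facial selectivity at C6 relative to C7 and C5-to-C6 regiochemistry: the (E)-nitro group is the two-point hydrogen-bond handle that lets the catalyst rather than the weakly biasing C7 centre choose the face, and the acidity of the C5 methylene together with the polarisation of the nitroalkene fixes the regiochemistry.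

Step 11
Reactants: 19 allyl 3-methyl-5-nitro-2-oxo-6-[(2R,4R)-4-[(tert-butyldimethylsilyl)oxy]-6-methylhept-5-en-2-yl]cyclohexane-1-carboxylate
Product: 21 (2S,4R,5S)-5-[(2R,4R)-4-[(tert-butyldimethylsilyl)oxy]-6-methylhept-5-en-2-yl]-2-methyl-4-nitrocyclohexan-1-one (plan locants: C4 ketone; C3 methyl and C1 nitro and C6 chain all equatorial), via keto acid 20 (not isolated)
Conditions: Pd(PPh3)4 (5 mol %), morpholine (10 equiv), THF, rt → 40 °C
Reagents that add atoms: none
Why: Tsuji-type palladium-catalysed deallylation transfers the allyl group to the excess morpholine and frees the β-keto acid, which loses CO2, and the amine then equilibrates the enolisable C3 and the nitro-bearing C1 so that the C3 methyl ends equatorial, which sets C3.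

Step 12
Reactants: 21 (2S,4R,5S)-5-[(2R,4R)-4-[(tert-butyldimethylsilyl)oxy]-6-methylhept-5-en-2-yl]-2-methyl-4-nitrocyclohexan-1-one
Product: 22 (1R,2S,4R,5S)-5-[(2R,4R)-4-[(tert-butyldimethylsilyl)oxy]-6-methylhept-5-en-2-yl]-2-methyl-4-nitrocyclohexan-1-ol (axial C4 hydroxyl cis to the C3 methyl)
Conditions: LiBH(s-Bu)3 (2.2 equiv), THF, −78 °C; aq NH4Cl (no alkaline peroxide)
Reagents that add atoms: none
Why: Hydride reduction with the bulky trialkylborohydride attacks the conformationally fixed cyclohexanone from the equatorial direction and gives the axial C4 alcohol cis to the equatorial C3 methyl, while the secondary nitro group is not reduced and any nitronate is reprotonated on work-up (C1 is erased in the next step).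

Step 13
Reactants: 22 (1R,2S,4R,5S)-5-[(2R,4R)-4-[(tert-butyldimethylsilyl)oxy]-6-methylhept-5-en-2-yl]-2-methyl-4-nitrocyclohexan-1-ol
Product: 24 (2S,4R,5S)-2-[(2R,4R)-4-[(tert-butyldimethylsilyl)oxy]-6-methylhept-5-en-2-yl]-4-hydroxy-5-methylcyclohexan-1-one (plan locants: C1 ketone; C4 axial hydroxyl), via sodium nitronate 23 (not isolated)
Conditions: NaOMe, MeOH, 0 °C; then aq TiCl3, NH4OAc (pH ca. 5), rt
Reagents that add atoms: water, O
Why: Reductive Nef reaction, in which trivalent titanium reduces the nitronate at nitrogen and the buffered aqueous medium hydrolyses the resulting C=N bond to the C1 ketone; the C6 chain, now α to the ketone, stays equatorial because that is also the thermodynamic arrangement.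

Step 14
Reactants: 24 (2S,4R,5S)-2-[(2R,4R)-4-[(tert-butyldimethylsilyl)oxy]-6-methylhept-5-en-2-yl]-4-hydroxy-5-methylcyclohexan-1-one
Product: 25 (2S,4R,5S)-4-hydroxy-2-[(2R,4R)-4-hydroxy-6-methylhept-5-en-2-yl]-5-methylcyclohexan-1-one
Conditions: HF·pyridine, pyridine, THF, 0 °C → rt
Reagents that add atoms: none
Why: Fluoride-mediated desilylation under pyridine buffering frees the C9 allylic alcohol without the strong acid that would ionise it.

Step 15
Reactants: 25 (2S,4R,5S)-4-hydroxy-2-[(2R,4R)-4-hydroxy-6-methylhept-5-en-2-yl]-5-methylcyclohexan-1-one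
Product: 26 (1R,2S,5S)-5-[(2R,4R)-4-acetoxy-6-methylhept-5-en-2-yl]-2-methyl-4-oxocyclohexyl acetate (acetates at C4 and C9)
Conditions: Ac2O, pyridine, DMAP (cat.), CH2Cl2, rt
Reagents that add atoms: acetic anhydride, CC(=O)OC(C)=O
Why: DMAP-catalysed acetylation esterifies both the axial C4 and the allylic C9 hydroxyl groups with retention, since only O–acyl bonds are formed.

Step 16
Reactants: 26 (1R,2S,5S)-5-[(2R,4R)-4-acetoxy-6-methylhept-5-en-2-yl]-2-methyl-4-oxocyclohexyl acetate
Product: 27 (1R,2S,4R,5S)-5-[(2R,4R)-4-acetoxy-6-methylhept-5-en-2-yl]-4-hydroxy-2-methylcyclohexyl acetate (equatorial C1 hydroxyl trans to the C6 chain)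
Conditions: (S)-Me-CBS oxazaborolidine (0.5 equiv), BH3·SMe2 (0.7 equiv), THF, −20 °C; MeOH quench
Reagents that add atoms: none
Why: Corey–Bakshi–Shibata reduction, in which the (S)-catalyst binds the ketone anti to the branched C6 side and delivers hydride to the axial face of C1 (the face small hydrides also prefer), giving the equatorial (1R) alcohol, while the acetates and the trisubstituted alkene are inert to the borane at this temperature.

Step 17
Reactants: 27 (1R,2S,4R,5S)-5-[(2R,4R)-4-acetoxy-6-methylhept-5-en-2-yl]-4-hydroxy-2-methylcyclohexyl acetate; 28 angelic acid [(Z)-2-methylbut-2-enoic acid]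
Product: 30 (1R,2S,4R,5S)-4-acetoxy-2-[(2R,4R)-4-acetoxy-6-methylhept-5-en-2-yl]-5-methylcyclohexyl (Z)-2-methylbut-2-enoate (CNP0286954.1), via mixed anhydride 29 (not isolated)
Conditions: 28, 2,4,6-trichlorobenzoyl chloride, Et3N, toluene, rt; then 27, 80 °C
Reagents that add atoms: none
Why: Yamaguchi-type esterification, in which the preformed angelic 2,4,6-trichlorobenzoic anhydride acylates the equatorial C1 alcohol at the less hindered angeloyl carbonyl on heating without a nucleophilic catalyst, conditions chosen to keep the (Z)-geometry of the angelate.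

**Compound list**

1 | methyl (R)-3-hydroxy-2-methylpropanoate | COC(=O)[C@H](C)CO | starting material
2 | methyl (S)-3-iodo-2-methylpropanoate | COC(=O)[C@H](C)CI | intermediate
3 | 3-methylbut-2-enoyl chloride | CC(C)=CC(=O)Cl | starting material
4 | [(2S)-3-methoxy-2-methyl-3-oxopropyl]zinc iodide | COC(=O)[C@H](C)C[Zn]I | intermediate
5 | methyl (R)-2,6-dimethyl-4-oxohept-5-enoate | COC(=O)[C@H](C)CC(=O)C=C(C)C | intermediate
6 | methyl (2R,4R)-4-hydroxy-2,6-dimethylhept-5-enoate | COC(=O)[C@H](C)C[C@H](C=C(C)C)O | intermediate
7 | methyl (2R,4R)-4-[(tert-butyldimethylsilyl)oxy]-2,6-dimethylhept-5-enoate | COC(=O)[C@H](C)C[C@H](C=C(C)C)O[Si](C)(C)C(C)(C)C | intermediate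
8 | (2R,4R)-4-[(tert-butyldimethylsilyl)oxy]-2,6-dimethylhept-5-enal | O=C[C@H](C)C[C@H](C=C(C)C)O[Si](C)(C)C(C)(C)C | intermediate
9 | nitromethane | C[N+](=O)[O-] | starting material
10 | (3R,5R)-5-[(tert-butyldimethylsilyl)oxy]-3,7-dimethyl-1-nitrooct-6-en-2-ol (C2 epimers) | O=[N+]([O-])CC(O)[C@H](C)C[C@H](C=C(C)C)O[Si](C)(C)C(C)(C)C | intermediate
11 | methanesulfonate of 10 | CS(=O)(=O)OC(C[N+](=O)[O-])[C@H](C)C[C@H](C=C(C)C)O[Si](C)(C)C(C)(C)C | intermediate
12 | (1E,3R,5R)-5-[(tert-butyldimethylsilyl)oxy]-3,7-dimethyl-1-nitroocta-1,6-diene | O=[N+]([O-])/C=C/[C@H](C)C[C@H](C=C(C)C)O[Si](C)(C)C(C)(C)C | intermediate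
13 | allyl acetate | CC(=O)OCC=C | starting material
14 | methacrolein | C=C(C)C=O | starting material
15 | lithium enolate of allyl acetate | C=C(O[Li])OCC=C | intermediate
16 | allyl 3-hydroxy-4-methylpent-4-enoate (racemic) | C=C(C)C(O)CC(=O)OCC=C | intermediate
17 | allyl 4-methyl-3-oxopent-4-enoate | C=C(C)C(=O)CC(=O)OCC=C | intermediate
18 | allyl 2-[(2R,3R,5R)-5-[(tert-butyldimethylsilyl)oxy]-3,7-dimethyl-1-nitrooct-6-en-2-yl]-4-methyl-3-oxopent-4-enoate (epimers at the keto ester carbon) | C=C(C)C(=O)C(C(=O)OCC=C)[C@H](C[N+](=O)[O-])[C@H](C)C[C@H](C=C(C)C)O[Si](C)(C)C(C)(C)C | intermediate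
19 | allyl 3-methyl-5-nitro-2-oxo-6-[(2R,4R)-4-[(tert-butyldimethylsilyl)oxy]-6-methylhept-5-en-2-yl]cyclohexane-1-carboxylate (C1 nitro, C3 methyl, C6 chain equatorial; C5 unfixed) | O=[N+]([O-])[C@@H]1C[C@H](C)C(=O)C(C(=O)OCC=C)[C@H]1[C@H](C)C[C@H](C=C(C)C)O[Si](C)(C)C(C)(C)C | intermediate
20 | β-keto acid from 19 | O=[N+]([O-])[C@@H]1C[C@H](C)C(=O)C(C(=O)O)[C@H]1[C@H](C)C[C@H](C=C(C)C)O[Si](C)(C)C(C)(C)C | intermediate
21 | (2S,4R,5S)-5-[(2R,4R)-4-[(tert-butyldimethylsilyl)oxy]-6-methylhept-5-en-2-yl]-2-methyl-4-nitrocyclohexan-1-one | O=[N+]([O-])[C@@H]1C[C@H](C)C(=O)C[C@H]1[C@H](C)C[C@H](C=C(C)C)O[Si](C)(C)C(C)(C)C | intermediate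
22 | (1R,2S,4R,5S)-5-[(2R,4R)-4-[(tert-butyldimethylsilyl)oxy]-6-methylhept-5-en-2-yl]-2-methyl-4-nitrocyclohexan-1-ol | O=[N+]([O-])[C@@H]1C[C@H](C)[C@H](O)C[C@H]1[C@H](C)C[C@H](C=C(C)C)O[Si](C)(C)C(C)(C)C | intermediate
23 | sodium nitronate of 22 | [Na+].[O-][N+]([O-])=C1C[C@H](C)[C@H](O)C[C@H]1[C@H](C)C[C@H](C=C(C)C)O[Si](C)(C)C(C)(C)C | intermediate
24 | (2S,4R,5S)-2-[(2R,4R)-4-[(tert-butyldimethylsilyl)oxy]-6-methylhept-5-en-2-yl]-4-hydroxy-5-methylcyclohexan-1-one | O=C1C[C@H](C)[C@H](O)C[C@H]1[C@H](C)C[C@H](C=C(C)C)O[Si](C)(C)C(C)(C)C | intermediate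
25 | (2S,4R,5S)-4-hydroxy-2-[(2R,4R)-4-hydroxy-6-methylhept-5-en-2-yl]-5-methylcyclohexan-1-one | O=C1C[C@H](C)[C@H](O)C[C@H]1[C@H](C)C[C@H](C=C(C)C)O | intermediate
26 | (1R,2S,5S)-5-[(2R,4R)-4-acetoxy-6-methylhept-5-en-2-yl]-2-methyl-4-oxocyclohexyl acetate | O=C1C[C@H](C)[C@H](OC(C)=O)C[C@H]1[C@H](C)C[C@H](C=C(C)C)OC(C)=O | intermediate
27 | (1R,2S,4R,5S)-5-[(2R,4R)-4-acetoxy-6-methylhept-5-en-2-yl]-4-hydroxy-2-methylcyclohexyl acetate | O[C@@H]1C[C@H](C)[C@H](OC(C)=O)C[C@H]1[C@H](C)C[C@H](C=C(C)C)OC(C)=O | intermediate
28 | angelic acid | C/C=C(/C)C(=O)O | starting material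
29 | angelic 2,4,6-trichlorobenzoic anhydride | C/C=C(/C)C(=O)OC(=O)c1c(Cl)cc(Cl)cc1Cl | intermediate
30 | (1R,2S,4R,5S)-4-acetoxy-2-[(2R,4R)-4-acetoxy-6-methylhept-5-en-2-yl]-5-methylcyclohexyl (Z)-2-methylbut-2-enoate | C/C=C(/C)C(=O)O[C@@H]1C[C@H](C)[C@H](OC(C)=O)C[C@H]1[C@H](C)C[C@H](C=C(C)C)OC(C)=O | target

**Step count and risks**

Total step count: 17.
Longest linear sequence: 15 steps (steps 1–7 and 10–17, from compound 1); steps 8–9 prepare the second partner.

Steps most likely to fail:

Step 10. Keto ester 17 is both donor and acceptor, so its self-condensation may outrun addition to the branched, slowly reacting nitroalkene. The amine catalyst may also deconjugate 12 and erode C7, or be mismatched with C7 and give poor facial selectivity. The fallback is a concerted thermal cycloaddition with a diene that is no Michael acceptor and needs no base. It sets out from 12: 2-(trimethylsilyloxy)-3-methylbuta-1,3-diene F1, made from commercial 3-methylbut-3-en-2-one with Me3SiOTf/Et3N, is heated with 12 in toluene at 80 °C. This Diels–Alder reaction forms C1–C2 and C5–C6 suprafacially and should give the trans silyl enol ether cycloadduct F2 with nitro para to the silyloxy carbon. K2CO3 in MeOH then cleaves the enol ether and equilibrates C3, returning to the route at 21. In this variant the facial choice rests on C7 alone, so the two C6 diastereomers would have to be separated at 21.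

Step 16. The bulky catalyst–borane complex must approach C1 axially next to the branched C6 substituent, so facial selectivity may be poor or the reduction sluggish. The fallback replaces hydride delivery by electron transfer and sets out from 26. SmI2 in THF with water as proton source (no amine additive, so the acetates survive) reduces the ketone through ketyl and carbanion stages whose protonation should favour the more stable equatorial carbinol, as in dissolving-metal reductions. It returns to the route at 27 and passes through no new compound (F0).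

Step 13. Reduction of the hindered secondary nitronate may be incomplete, or the allylic silyl ether may be lost in the acidic titanium medium. The fallback goes through the amine and sets out from 22. Zinc dust in AcOH/THF reduces the nitro group to (1R,2S,4R,5S)-4-amino-5-[(2R,4R)-4-[(tert-butyldimethylsilyl)oxy]-6-methylhept-5-en-2-yl]-2-methylcyclohexan-1-ol F3. This primary amine is converted into the ketone by transamination with 4-formyl-1-methylpyridinium benzenesulfonate (imine formation, prototropic shift with DBU, mild aqueous acid hydrolysis), returning to the route at 24.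

Further compounds
F1 | step 10 | 2-(trimethylsilyloxy)-3-methylbuta-1,3-diene | C=C(C)C(=C)O[Si](C)(C)C
F2 | step 10 | trimethylsilyl enol ether cycloadduct (C3=C4 enol ether; C1 nitro trans to the C6 chain) | O=[N+]([O-])[C@@H]1CC(C)=C(O[Si](C)(C)C)C[C@H]1[C@H](C)C[C@H](C=C(C)C)O[Si](C)(C)C(C)(C)C
F0 | step 16 | none | none
F3 | step 13 | (1R,2S,4R,5S)-4-amino-5-[(2R,4R)-4-[(tert-butyldimethylsilyl)oxy]-6-methylhept-5-en-2-yl]-2-methylcyclohexan-1-ol | N[C@@H]1C[C@H](C)[C@H](O)C[C@H]1[C@H](C)C[C@H](C=C(C)C)O[Si](C)(C)C(C)(C)C
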